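**Retrosynthetic overview**
- The target, (3R,4R)-7-oxomatairesinol, comes from O-debenzylation of the trans keto-lactone; C8 (α to the ketone) is set last by equilibration to trans.
- The lactone comes from dehydrogenation of a γ-lactol, the same lactol → lactone half-reaction by which the plant dehydrogenase closes this ring.
- The lactol comes from a 9-hydroxy-9′-aldehyde made by an enantioselective radical 8–8′ coupling of two C6–C3 units (α-keto C8 radical plus chiral enamine at C8′, the amine catalyst standing in for the dirigent protein); the 9-OH captures C9′ in the same flask.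
- The C6–C3 units are a 3-arylpropanal (Heck reaction of an aryl bromide with allyl alcohol) and an α-bromo-β-hydroxy ketone (phenacyl bromide plus formaldehyde).
- Ring order: both arenes are bought; the only ring built is the oxolane, closed as the lactol in the coupling step and then oxidised to the lactone.

Assumption: lignan numbering is used in the comments (aroyl half C7–C9, benzyl half C7′–C9′, lactone C=O is C9′), and 1 and 4 are bought as the benzyl ethers.

**Step 1**
Reactants: 1 1-(benzyloxy)-4-bromo-2-methoxybenzene; 2 allyl alcohol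
Product: 3 3-[4-(benzyloxy)-3-methoxyphenyl]propanal
Conditions: Pd(OAc)2 (3 mol %), Bu4NCl, NaHCO3, DMF, 90 °C
Reagents that add atoms: none
Why: Jeffery-type Heck arylation of allyl alcohol, in which β-hydride elimination toward the carbinol carbon and enol–aldehyde tautomerisation give the saturated 3-arylpropanal directly; no stereocentre is formed.

**Step 2**
Reactants: 4 2-bromo-1-[4-(benzyloxy)-3-methoxyphenyl]ethan-1-one; 5 formaldehyde (monomeric, from cracked paraformaldehyde)
Product: 6 (±)-1-[4-(benzyloxy)-3-methoxyphenyl]-2-bromo-3-hydroxypropan-1-one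
Conditions: TiCl4, i-Pr2NEt, CH2Cl2, −78 °C; then HCHO (THF), −78 → −40 °C; aq. NH4Cl
Reagents that add atoms: none
Why: Soft-enolisation titanium aldol of an α-bromo ketone with formaldehyde (interrupted Darzens reaction), in which the chelated, non-basic titanium aldolate neither closes to the epoxide nor enolises again, so the mono-hydroxymethyl bromohydrin results; its stereocentre becomes a radical in step 3, so the racemate is used.

**Step 3**
Reactants: 3 3-[4-(benzyloxy)-3-methoxyphenyl]propanal (2 equiv); 6 (±)-1-[4-(benzyloxy)-3-methoxyphenyl]-2-bromo-3-hydroxypropan-1-one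
Product: 8 {(4R)-4-[4-(benzyloxy)-3-methoxybenzyl]-5-hydroxyoxolan-3-yl}[4-(benzyloxy)-3-methoxyphenyl]methanone (lactol; C3/C5 epimer mixture), via γ-hydroxy aldehyde 7 (not isolated)
Conditions: (2R,5S)-2-tert-butyl-3,5-dimethylimidazolidin-4-one·TfOH (20 mol %), Ru(bpy)3Cl2 (0.5 mol %), 2,6-lutidine, DMF, blue LED, 23 °C
Reagents that add atoms: none
Why: Proposed new method: the closest known reaction type is the MacMillan photoredox/chiral-enamine α-alkylation of aldehydes with phenacyl bromides, extended here to a secondary α-bromo-β-hydroxy ketone; Ru(I) reduces the C–Br bond of 6 to the electrophilic C8 α-keto radical, which adds to the Si face of the E-enamine of 3 (Re face shielded by the C5 methyl of the catalyst) and sets C8′ as R, then oxidation of the α-amino radical gives an iminium that the 9-OH captures and water hydrolyses to the lactol, which also protects C8′ from racemisation, while C8 and the anomeric carbon stay as mixtures.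

**Step 4**
Reactants: 8 lactol (C3/C5 epimer mixture)
Product: 10 (3R,4R)-4-[4-(benzyloxy)-3-methoxybenzoyl]-3-[4-(benzyloxy)-3-methoxybenzyl]oxolan-2-one, via C4-epimeric lactone mixture 9 (not isolated)
Conditions: TEMPO (10 mol %), PhI(OAc)2, CH2Cl2, rt; aq. NaHCO3 wash; then DBU (0.2 equiv), CH2Cl2, 0 °C → rt
Reagents that add atoms: none
Why: TEMPO/oxoammonium dehydrogenation of the lactol to the γ-lactone (the chemical counterpart of the enzymatic lactol oxidation), after which catalytic DBU epimerises only the more acidic ketone α-carbon C8 (ring C4) to the thermodynamically favoured trans isomer, while C8′ (ring C3, α to the lactone) is not deprotonated and the ring C–O bond is poorly aligned for E1cB opening.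

**Step 5**
Reactants: 10 (3R,4R)-4-[4-(benzyloxy)-3-methoxybenzoyl]-3-[4-(benzyloxy)-3-methoxybenzyl]oxolan-2-one
Product: 11 (3R,4R)-4-(4-hydroxy-3-methoxybenzoyl)-3-(4-hydroxy-3-methoxybenzyl)oxolan-2-one (7-oxomatairesinol, CNP0159909.1)
Conditions: H2 (1 atm), 10 % Pd/C, EtOAc–THF, rt, stopped at complete debenzylation
Reagents that add atoms: none
Why: Catalytic hydrogenolysis of the two aryl benzyl ethers, which under neutral conditions is much faster than reduction of the electron-rich α-branched aryl ketone; no stereocentre is touched.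

**Compound list**
1 | 1-(benzyloxy)-4-bromo-2-methoxybenzene | COc1cc(Br)ccc1OCc1ccccc1 | starting material
2 | allyl alcohol (prop-2-en-1-ol) | C=CCO | starting material
3 | 3-[4-(benzyloxy)-3-methoxyphenyl]propanal | COc1cc(CCC=O)ccc1OCc1ccccc1 | intermediate
4 | 2-bromo-1-[4-(benzyloxy)-3-methoxyphenyl]ethan-1-one | COc1cc(C(=O)CBr)ccc1OCc1ccccc1 | starting material
5 | formaldehyde | C=O | starting material
6 | (±)-1-[4-(benzyloxy)-3-methoxyphenyl]-2-bromo-3-hydroxypropan-1-one | COc1cc(C(=O)C(Br)CO)ccc1OCc1ccccc1 | intermediate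
7 | (2R)-2-[4-(benzyloxy)-3-methoxybenzyl]-4-[4-(benzyloxy)-3-methoxyphenyl]-3-(hydroxymethyl)-4-oxobutanal, both C3 epimers | COc1cc(C[C@@H](C=O)C(CO)C(=O)c2ccc(OCc3ccccc3)c(OC)c2)ccc1OCc1ccccc1 | intermediate
8 | {(4R)-4-[4-(benzyloxy)-3-methoxybenzyl]-5-hydroxyoxolan-3-yl}[4-(benzyloxy)-3-methoxyphenyl]methanone, lactol, mixture at C3 and C5 | COc1cc(C[C@H]2C(O)OCC2C(=O)c2ccc(OCc3ccccc3)c(OC)c2)ccc1OCc1ccccc1 | intermediate
9 | (3R)-4-[4-(benzyloxy)-3-methoxybenzoyl]-3-[4-(benzyloxy)-3-methoxybenzyl]oxolan-2-one, both C4 epimers | COc1cc(C[C@H]2C(=O)OCC2C(=O)c2ccc(OCc3ccccc3)c(OC)c2)ccc1OCc1ccccc1 | intermediate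
10 | (3R,4R)-4-[4-(benzyloxy)-3-methoxybenzoyl]-3-[4-(benzyloxy)-3-methoxybenzyl]oxolan-2-one (trans) | COc1cc(C[C@H]2C(=O)OC[C@@H]2C(=O)c2ccc(OCc3ccccc3)c(OC)c2)ccc1OCc1ccccc1 | intermediate
11 | (3R,4R)-4-(4-hydroxy-3-methoxybenzoyl)-3-(4-hydroxy-3-methoxybenzyl)oxolan-2-one (trans) | COc1cc(C[C@H]2C(=O)OC[C@@H]2C(=O)c2ccc(O)c(OC)c2)ccc1O | target

**Totals**
Total step count: 5. Longest linear sequence: 4 steps (1 → 3 → 8 → 10 → 11, or 4 → 6 → 8 → 10 → 11).

**Steps most likely to fail**

Step 3 is the most exposed: the secondary, hydroxylated α-keto radical may add slowly to the enamine or be reduced instead, and the enantioselectivity with this radical is untested. The fallback sets out from 3 and 4 and comes back at 8. The same dual catalysis is run with the primary bromide 4, the directly precedented case, to give (2R)-2-[4-(benzyloxy)-3-methoxybenzyl]-4-[4-(benzyloxy)-3-methoxyphenyl]-4-oxobutanal F1. The crude aldehyde is masked with HC(OMe)3/MeOH/PPTS as dimethyl acetal F2. C9 is then added by a base-catalysed aldol with formaldehyde 5 (paraformaldehyde, cat. K2CO3, DMSO, rt) to give hydroxymethyl ketone F3. Finally 1 M HCl in THF unmasks the aldehyde, which closes to lactol 8. Carbon–carbon coupling and ring closure are thus separated, and step 2 is no longer needed.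

Step 2 is the second risk: the bromohydrin may close to the epoxy ketone, add a second formaldehyde, or suffer Br/Cl exchange on titanium. The fallback sets out from 4 and comes back at 6. TMSOTf/Et3N in CH2Cl2 at 0 °C converts 4 into (Z)-silyl enol ether F4, which is isolated and hydroxymethylated with aqueous formaldehyde 5 under Yb(OTf)3 catalysis in THF–water (Mukaiyama-type aldol in water). No basic aldolate exists at any point, so neither epoxide closure nor a second aldol can occur.

Step 4 is the third risk: DBU could open the β-acyloxy ketone by E1cB or give incomplete cis → trans conversion, and lactol oxidation may be slow. The fallback sets out from 8 and comes back at 10. Pinnick oxidation (NaClO2, NaH2PO4, 2-methyl-2-butene, t-BuOH–H2O) of the open hydroxy-aldehyde tautomer gives hydroxy acid F5. Catalytic p-TsOH in toluene at 60 °C then closes the lactone and equilibrates C8 through the enol under acid, avoiding base altogether.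

**Further compounds**
F1 | step 3 | (2R)-2-[4-(benzyloxy)-3-methoxybenzyl]-4-[4-(benzyloxy)-3-methoxyphenyl]-4-oxobutanal | COc1cc(C[C@@H](C=O)CC(=O)c2ccc(OCc3ccccc3)c(OC)c2)ccc1OCc1ccccc1
F2 | step 3 | (3R)-3-[4-(benzyloxy)-3-methoxybenzyl]-1-[4-(benzyloxy)-3-methoxyphenyl]-4,4-dimethoxybutan-1-one | COc1cc(C[C@@H](C(OC)OC)CC(=O)c2ccc(OCc3ccccc3)c(OC)c2)ccc1OCc1ccccc1
F3 | step 3 | (3R)-3-[4-(benzyloxy)-3-methoxybenzyl]-1-[4-(benzyloxy)-3-methoxyphenyl]-2-(hydroxymethyl)-4,4-dimethoxybutan-1-one, both C2 epimers | COc1cc(C[C@@H](C(OC)OC)C(CO)C(=O)c2ccc(OCc3ccccc3)c(OC)c2)ccc1OCc1ccccc1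
F4 | step 2 | (Z)-{[1-(4-(benzyloxy)-3-methoxyphenyl)-2-bromoethenyl]oxy}trimethylsilane | COc1cc(/C(O[Si](C)(C)C)=C/Br)ccc1OCc1ccccc1
F5 | step 4 | (2R)-2-[4-(benzyloxy)-3-methoxybenzyl]-4-[4-(benzyloxy)-3-methoxyphenyl]-3-(hydroxymethyl)-4-oxobutanoic acid, both C3 epimers | COc1cc(C[C@@H](C(=O)O)C(CO)C(=O)c2ccc(OCc3ccccc3)c(OC)c2)ccc1OCc1ccccc1
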